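**Plan**

- Retrosynthesis: the seven O–benzyl bonds are cut first, then O1–C2 and C3–C4 of the upper pyran (o-quinone methide plus 4-benzyloxystyrene), then the bond from the carbinol carbon (future upper C4) to epicatechin C8 (aryllithium plus salicylaldehyde).
- Enabling feature: in the upper C ring, O1 and C4 both sit on resorcinol ring A (at C8a and C4a), C2–C3 with its 4-hydroxyphenyl group is a 4-hydroxystyrene unit, and C4 carries C8 of epicatechin. The ring is therefore the [4+2] adduct of a ring-A o-quinone methide and a styrene.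
- Forward: the three rings of the lower unit come intact from (−)-epicatechin. Benzylation, C8 bromination, bromine–lithium exchange and addition to a 2-silyloxybenzaldehyde attach ring A of the upper unit. The upper pyran is the only ring closed (step 8), and that step also brings in the C2–C3–aryl unit.
- Stereochemistry: lower C2 and C3 (2R,3R) come from epicatechin and are never touched. Upper C2 and C4 are set together: cis by endo addition to the E-quinone methide, (2S,4S) by a chiral Brønsted acid bound to the quinone methide oxygen. The wrong-face cis isomer is a diastereomer and separable.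
- One global hydrogenolysis ends the route.

Key step: step 8

Assumption: the sense of induction of the chiral acid on this new quinone methide cannot be derived with certainty, so the enantiomer of the acid is not assigned in advance.

**Route**

Step 1
Reactants: 1 (−)-epicatechin
Product: 2 5,7,3',4'-tetra-O-benzylepicatechin
Conditions: BnBr (4.2 equiv), K2CO3, DMF, 0 °C → rt, Ar
Reagents that add atoms: benzyl bromide, BrCc1ccccc1
Why: Williamson etherification with a carbonate base alkylates only the four phenols and leaves the secondary 3-hydroxyl free, and the mild base and low temperature keep C2 from epimerising by base-induced opening of the pyran ring.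

Step 2
Reactants: 2 5,7,3',4'-tetra-O-benzylepicatechin
Product: 3 8-bromo-5,7,3',4'-tetra-O-benzylepicatechin
Conditions: NBS (1.0 equiv), CH2Cl2, −78 °C → rt
Reagents that add atoms: N-bromosuccinimide, O=C1CCC(=O)N1Br
Why: Electrophilic aromatic bromination of the phloroglucinol-type ring goes to C8, which is flanked by one benzyloxy group and the ring oxygen, in preference to C6 between two benzyloxy groups, as is established for this substrate class.

Step 3
Reactants: 3 8-bromo-5,7,3',4'-tetra-O-benzylepicatechin
Product: 4 8-bromo-3,5,7,3',4'-penta-O-benzylepicatechin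
Conditions: NaH, BnBr, Bu4NI (cat.), THF, 0 °C → rt
Reagents that add atoms: benzyl bromide, BrCc1ccccc1
Why: Williamson etherification of the sodium alkoxide converts the axial 3-hydroxyl into an ether that is inert to the aryllithium and falls in the final hydrogenolysis, with the aryl bromide and both stereocentres untouched.

Step 4
Reactants: 5 4-benzyloxy-2-hydroxybenzaldehyde (commercial)
Product: 6 4-benzyloxy-2-(triisopropylsilyloxy)benzaldehyde
Conditions: TIPSCl, imidazole, DMF, rt
Reagents that add atoms: chlorotriisopropylsilane, CC(C)[Si](Cl)(C(C)C)C(C)C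
Why: Silyl ether formation masks the acidic phenol for the organolithium step with a bulky group that resists transfer to a neighbouring alkoxide and later leaves with fluoride under non-acidic conditions.

Step 5
Reactants: 4 8-bromo-3,5,7,3',4'-penta-O-benzylepicatechin; 6 4-benzyloxy-2-(triisopropylsilyloxy)benzaldehyde
Product: 8 (4-benzyloxy-2-triisopropylsilyloxyphenyl)(penta-O-benzylepicatechin-8-yl)methanol (both carbinol epimers), via 8-lithio-penta-O-benzylepicatechin 7 (not isolated)
Conditions: t-BuLi (2.0 equiv), THF, −78 °C; then 6, −78 °C; H2O quench at −78 °C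
Reagents that add atoms: none
Why: Bromine–lithium exchange outruns any deprotonation of the benzyl ethers and gives the C8 aryllithium, whose 1,2-addition to the non-enolisable aldehyde forms the C8–carbinol bond (the future C4–C8 link); the carbinol centre forms without control, which does not matter because it becomes sp2 in the quinone methide.

Step 6
Reactants: 8 (4-benzyloxy-2-triisopropylsilyloxyphenyl)(penta-O-benzylepicatechin-8-yl)methanol
Product: 9 (4-benzyloxy-2-hydroxyphenyl)(penta-O-benzylepicatechin-8-yl)methanol (both carbinol epimers)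
Conditions: TBAF (1.1 equiv), THF, 0 °C; H2O work-up; filtration through Et3N-deactivated silica, used promptly
Reagents that add atoms: none
Why: Fluoride-mediated desilylation of the aryl silyl ether runs under basic, non-ionising conditions, so the phenol ortho to the carbinol is set free without loss of the acid-labile benzylic hydroxyl and without touching the benzyl ethers.

Step 7
Reactants: 10 4-benzyloxybenzaldehyde
Product: 11 4-benzyloxystyrene
Conditions: Ph3PCH3Br, KOtBu, THF, 0 °C → rt
Reagents that add atoms: methyltriphenylphosphonium bromide, C[P+](c1ccccc1)(c1ccccc1)c1ccccc1.[Br-]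
Why: Wittig methylenation of a non-enolisable aromatic aldehyde with the unstabilised ylide gives the terminal styrene directly, with no stereochemical element involved.

Step 8
Reactants: 9 (4-benzyloxy-2-hydroxyphenyl)(penta-O-benzylepicatechin-8-yl)methanol; 11 4-benzyloxystyrene
Product: 13 hepta-O-benzyl (2S,4S)-4',7-dihydroxyflavan-(4→8)-epicatechin (2,4-cis), via ring-A o-quinone methide 12 (not isolated)
Conditions: 11 (3 equiv), 3,3'-bis(2,4,6-triisopropylphenyl)-BINOL N-triflylphosphoramide (10 mol%; the enantiomer that gives the (2S,4S) adduct), 5 Å MS, CH2Cl2 (dilute), −40 → 0 °C; Et3N quench; chromatography to remove the minor cis diastereomer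
Reagents that add atoms: none
Why: The chiral acid protonates the benzylic hydroxyl of 9, which leaves as water with the help of the ortho phenol and the trioxygenated epicatechin ring, to give the E-configured o-quinone methide 12 held to the catalyst by a hydrogen bond at its oxygen; this electron-poor 1-oxadiene adds the electron-rich alkene of 11 in an inverse-demand, concerted but asynchronous [4+2] cycloaddition in which C3–C4 forms ahead of O1–C2 and ring A regains aromaticity. The closest known reaction type is the chiral N-triflylphosphoramide- or phosphoric acid-catalysed hetero-Diels–Alder reaction of o-quinone methides from 2-hydroxybenzhydrols with styrenes, which gives 2,4-cis-diarylchromans. The upper pyran is the one ring closed, as a six-membered [4+2] annulation (a 6-endo closure of the phenolic oxygen onto the benzylic carbon if the reaction runs stepwise). C4 and C2 arise together: their cis relation follows from the endo approach of the styrene aryl group to the E-quinone methide and is also the diequatorial, thermodynamically preferred arrangement, while the face of 12 that is attacked, and so the absolute (2S,4S) sense, is set by the chiral pocket of the catalyst, with the (2R,3R) epicatechin unit as a weak second director. The regioselectivity needed is secured by the substrate twice: only the phenol ortho to the carbinol is free, so only this quinone methide can form, and the p-benzyloxyphenyl group stabilises positive charge at the internal alkene carbon, so that this carbon becomes C2 on oxygen. Full benzyl protection leaves no competing heteroatom nucleophile, and the (2R,4R) cis isomer, being a diastereomer of 13, can be removed by chromatography.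

Step 9
Reactants: 13 hepta-O-benzyl (2S,4S)-4',7-dihydroxyflavan-(4→8)-epicatechin
Product: 14 (2S,4S)-4',7-dihydroxyflavan-(4→8)-(−)-epicatechin (target)
Conditions: H2 (1 atm), 20% Pd(OH)2/C, THF/MeOH/H2O, rt; filtration under Ar, Sephadex LH-20
Reagents that add atoms: none
Why: Catalytic hydrogenolysis cleaves the six aryl benzyl ethers and the one alkyl benzyl ether, while the cyclic benzylic C2–O1 bonds of both pyrans and the doubly benzylic C4–H survive such mild conditions in flavan chemistry, so all four stereocentres are kept.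

**Compound list**

1 | (−)-epicatechin, (2R,3R)-2-(3,4-dihydroxyphenyl)chroman-3,5,7-triol | O[C@@H]1Cc2c(O)cc(O)cc2O[C@@H]1c1ccc(O)c(O)c1 | starting material
2 | 5,7,3',4'-tetra-O-benzylepicatechin (2R,3R; free 3-OH) | c1c(OCc2ccccc2)cc(OCc2ccccc2)c2c1O[C@H](c1ccc(OCc3ccccc3)c(OCc3ccccc3)c1)[C@H](O)C2 | intermediate
3 | 8-bromo-5,7,3',4'-tetra-O-benzylepicatechin | Brc1c(OCc2ccccc2)cc(OCc2ccccc2)c2c1O[C@H](c1ccc(OCc3ccccc3)c(OCc3ccccc3)c1)[C@H](O)C2 | intermediate
4 | 8-bromo-3,5,7,3',4'-penta-O-benzylepicatechin | Brc1c(OCc2ccccc2)cc(OCc2ccccc2)c2c1O[C@H](c1ccc(OCc3ccccc3)c(OCc3ccccc3)c1)[C@H](OCc1ccccc1)C2 | intermediate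
5 | 4-benzyloxy-2-hydroxybenzaldehyde | O=Cc1ccc(OCc2ccccc2)cc1O | starting material
6 | 4-benzyloxy-2-(triisopropylsilyloxy)benzaldehyde | O=Cc1ccc(OCc2ccccc2)cc1O[Si](C(C)C)(C(C)C)C(C)C | intermediate
7 | 8-lithio-3,5,7,3',4'-penta-O-benzylepicatechin (not isolated) | [Li]c1c(OCc2ccccc2)cc(OCc2ccccc2)c2c1O[C@H](c1ccc(OCc3ccccc3)c(OCc3ccccc3)c1)[C@H](OCc1ccccc1)C2 | intermediate
8 | (4-benzyloxy-2-triisopropylsilyloxyphenyl)(penta-O-benzylepicatechin-8-yl)methanol, both carbinol epimers | OC(c1ccc(OCc2ccccc2)cc1O[Si](C(C)C)(C(C)C)C(C)C)c1c(OCc2ccccc2)cc(OCc2ccccc2)c2c1O[C@H](c1ccc(OCc3ccccc3)c(OCc3ccccc3)c1)[C@H](OCc1ccccc1)C2 | intermediate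
9 | (4-benzyloxy-2-hydroxyphenyl)(penta-O-benzylepicatechin-8-yl)methanol, both carbinol epimers | OC(c1ccc(OCc2ccccc2)cc1O)c1c(OCc2ccccc2)cc(OCc2ccccc2)c2c1O[C@H](c1ccc(OCc3ccccc3)c(OCc3ccccc3)c1)[C@H](OCc1ccccc1)C2 | intermediate
10 | 4-benzyloxybenzaldehyde | O=Cc1ccc(OCc2ccccc2)cc1 | starting material
11 | 4-benzyloxystyrene | C=Cc1ccc(OCc2ccccc2)cc1 | intermediate
12 | (E)-3-benzyloxy-6-[(penta-O-benzylepicatechin-8-yl)methylidene]cyclohexa-2,4-dien-1-one, the ring-A o-quinone methide (not isolated) | O=C1C=C(OCc2ccccc2)C=C/C1=C\c1c(OCc2ccccc2)cc(OCc2ccccc2)c2c1O[C@H](c1ccc(OCc3ccccc3)c(OCc3ccccc3)c1)[C@H](OCc1ccccc1)C2 | intermediate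
13 | hepta-O-benzyl target: (2S,4S)-7-benzyloxy-2-(4-benzyloxyphenyl)chroman-4-yl unit (2,4-cis) joined through C4 to C8 of penta-O-benzyl-(2R,3R)-epicatechin | C(c1ccccc1)Oc1ccc([C@@H]2C[C@H](c3c(OCc4ccccc4)cc(OCc4ccccc4)c4c3O[C@H](c3ccc(OCc5ccccc5)c(OCc5ccccc5)c3)[C@H](OCc3ccccc3)C4)c3ccc(OCc4ccccc4)cc3O2)cc1 | intermediate
14 | CNP0298337.1, (2R,3R)-2-(3,4-dihydroxyphenyl)-8-[(2S,4S)-7-hydroxy-2-(4-hydroxyphenyl)chroman-4-yl]chroman-3,5,7-triol | Oc1ccc([C@@H]2C[C@H](c3c(O)cc(O)c4c3O[C@H](c3ccc(O)c(O)c3)[C@H](O)C4)c3ccc(O)cc3O2)cc1 | target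

**Count**

Total steps: 9. Longest linear sequence: 7 (steps 1, 2, 3, 5, 6, 8, 9 from epicatechin); steps 4 and 7 are one-step side branches.

**Steps most likely to fail**

1. Step 8. The catalyst may discriminate poorly between the two faces of the hindered, donor-stabilised quinone methide. The quinone methide may also be consumed by Friedel–Crafts self-condensation on the electron-rich rings, or the styrene by cationic oligomerisation. The fallback builds the upper pyran with its C2 configuration before the interflavan bond is made; it sets out from 4 and comes back at 13. Commercial (S)-liquiritigenin, (2S)-7,4'-dihydroxyflavanone, O=C1C[C@@H](c2ccc(O)cc2)Oc2cc(O)ccc12, is benzylated on both phenols under Mitsunobu conditions (BnOH, PPh3, DIAD, THF, 0 °C), which avoid the basic ring-opening that racemises flavanones, to give (2S)-7,4'-bis(benzyloxy)flavanone F1. Aryllithium 7, made from 4 as in step 5, is added to the C4 ketone of F1 at −78 °C to give the tertiary 4-aryl-flavan-4-ol F2 as either C4 epimer. Ionic hydrogenation (Et3SiH, CF3CO2H, CH2Cl2, −78 °C) then reduces the bis-benzylic cation by axial hydride delivery, which places the C4 aryl group equatorial and cis to the C2 aryl group and gives 13.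

2. Step 5. The di-ortho-substituted aryllithium may be protonated before it adds, or the silyl group may move to the new alkoxide and leave as silanolate, releasing the quinone methide while organolithium is still present. The fallback reverses the roles of the partners and uses no silyl group; it sets out from 4 and comes back at 9, so that steps 5 and 6 are both replaced. Aryllithium 7, made as in step 5, is quenched with DMF to give 8-formyl-3,5,7,3',4'-penta-O-benzylepicatechin F3. Commercial 5-benzyloxy-2-bromophenol, Oc1cc(OCc2ccccc2)ccc1Br, is treated with n-BuLi (2.1 equiv, THF, −78 → 0 °C) to give lithium 5-benzyloxy-2-lithiophenoxide F4, which adds to the aldehyde of F3 and gives the phenol–carbinol 9 directly after aqueous work-up.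

3. Step 9. Cleavage of the hindered secondary 3-O-benzyl ether may be incomplete, and the long exposure this invites may open the upper pyran by hydrogenolysis at its p-oxygenated benzylic C2–O1 bond. The fallback carries the 3-hydroxyl as a silyl ether so that only aryl benzyl ethers remain for a short hydrogenolysis; it sets out from 3 and comes back at 14. Bromide 3 is silylated (TBSCl, imidazole, DMF) to give 8-bromo-3-O-tert-butyldimethylsilyl-5,7,3',4'-tetra-O-benzylepicatechin F5. Bromine–lithium exchange as in step 5 gives the corresponding 8-lithio compound F6, which adds to 6 to give the bis-silylated carbinol F7. One equivalent of TBAF at 0 °C frees only the phenol, since aryl silyl ethers cleave far faster than the hindered secondary alkyl ether, and gives the phenol–carbinol F8. Under the conditions of step 8, F8 loses water to the 3-O-silylated quinone methide F9, which adds 11 to give the hexa-O-benzyl 3-O-silyl cycloadduct F10. TBAF at rt to 40 °C removes the 3-O-silyl group and gives the hexa-O-benzyl 3-alcohol F11, and hydrogenolysis over Pd(OH)2/C then gives 14.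

**Further compounds**

F1 | step 8 | (2S)-7,4'-bis(benzyloxy)flavanone | C(c1ccccc1)Oc1ccc([C@@H]2CC(=O)c3ccc(OCc4ccccc4)cc3O2)cc1
F2 | step 8 | (2S)-7-benzyloxy-2-(4-benzyloxyphenyl)-4-(penta-O-benzylepicatechin-8-yl)chroman-4-ol, either C4 epimer | C(c1ccccc1)Oc1ccc([C@@H]2CC(O)(c3c(OCc4ccccc4)cc(OCc4ccccc4)c4c3O[C@H](c3ccc(OCc5ccccc5)c(OCc5ccccc5)c3)[C@H](OCc3ccccc3)C4)c3ccc(OCc4ccccc4)cc3O2)cc1
F3 | step 5 | 8-formyl-3,5,7,3',4'-penta-O-benzylepicatechin | O=Cc1c(OCc2ccccc2)cc(OCc2ccccc2)c2c1O[C@H](c1ccc(OCc3ccccc3)c(OCc3ccccc3)c1)[C@H](OCc1ccccc1)C2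
F4 | step 5 | lithium 5-benzyloxy-2-lithiophenoxide | [Li]Oc1cc(OCc2ccccc2)ccc1[Li]
F5 | step 9 | 8-bromo-3-O-tert-butyldimethylsilyl-5,7,3',4'-tetra-O-benzylepicatechin | Brc1c(OCc2ccccc2)cc(OCc2ccccc2)c2c1O[C@H](c1ccc(OCc3ccccc3)c(OCc3ccccc3)c1)[C@H](O[Si](C)(C)C(C)(C)C)C2
F6 | step 9 | 8-lithio-3-O-tert-butyldimethylsilyl-5,7,3',4'-tetra-O-benzylepicatechin | [Li]c1c(OCc2ccccc2)cc(OCc2ccccc2)c2c1O[C@H](c1ccc(OCc3ccccc3)c(OCc3ccccc3)c1)[C@H](O[Si](C)(C)C(C)(C)C)C2
F7 | step 9 | (4-benzyloxy-2-triisopropylsilyloxyphenyl)(3-O-tert-butyldimethylsilyl-5,7,3',4'-tetra-O-benzylepicatechin-8-yl)methanol, both carbinol epimers | OC(c1ccc(OCc2ccccc2)cc1O[Si](C(C)C)(C(C)C)C(C)C)c1c(OCc2ccccc2)cc(OCc2ccccc2)c2c1O[C@H](c1ccc(OCc3ccccc3)c(OCc3ccccc3)c1)[C@H](O[Si](C)(C)C(C)(C)C)C2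
F8 | step 9 | (4-benzyloxy-2-hydroxyphenyl)(3-O-tert-butyldimethylsilyl-5,7,3',4'-tetra-O-benzylepicatechin-8-yl)methanol, both carbinol epimers | OC(c1ccc(OCc2ccccc2)cc1O)c1c(OCc2ccccc2)cc(OCc2ccccc2)c2c1O[C@H](c1ccc(OCc3ccccc3)c(OCc3ccccc3)c1)[C@H](O[Si](C)(C)C(C)(C)C)C2
F9 | step 9 | (E)-3-benzyloxy-6-[(3-O-tert-butyldimethylsilyl-5,7,3',4'-tetra-O-benzylepicatechin-8-yl)methylidene]cyclohexa-2,4-dien-1-one | O=C1C=C(OCc2ccccc2)C=C/C1=C\c1c(OCc2ccccc2)cc(OCc2ccccc2)c2c1O[C@H](c1ccc(OCc3ccccc3)c(OCc3ccccc3)c1)[C@H](O[Si](C)(C)C(C)(C)C)C2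
F10 | step 9 | hexa-O-benzyl 3-O-tert-butyldimethylsilyl (2S,4S)-4',7-dihydroxyflavan-(4→8)-epicatechin | C(c1ccccc1)Oc1ccc([C@@H]2C[C@H](c3c(OCc4ccccc4)cc(OCc4ccccc4)c4c3O[C@H](c3ccc(OCc5ccccc5)c(OCc5ccccc5)c3)[C@H](O[Si](C)(C)C(C)(C)C)C4)c3ccc(OCc4ccccc4)cc3O2)cc1
F11 | step 9 | hexa-O-benzyl (2S,4S)-4',7-dihydroxyflavan-(4→8)-epicatechin with free 3-OH | C(c1ccccc1)Oc1ccc([C@@H]2C[C@H](c3c(OCc4ccccc4)cc(OCc4ccccc4)c4c3O[C@H](c3ccc(OCc5ccccc5)c(OCc5ccccc5)c3)[C@H](O)C4)c3ccc(OCc4ccccc4)cc3O2)cc1
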